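**Strategy.** Everything rests on cutting two bonds of the cyclopentane, C1–C5 (the ring-fusion bond) and C3–C4 (guaiane numbering). The feature exploited is the C1=C10 double bond: exocyclic to the five-membered ring yet endocyclic in the seven-membered ring, it is read as the alkylidene of an alkylidenecyclopropane whose ring carbons become C1, C2 and C3. A proximal-mode (3+2) cycloaddition under zerovalent nickel joins this unit to a tethered (Z)-propenyl group, closing both carbocycles at once, keeping the tetrasubstituted olefin and setting C4 and C5. The precursor is an open chain whose C7 and C8 centres (chiral-pool epoxide, Fráter–Seebach alkylation) are locked in a temporary 1,3-dioxane.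

Key step: step 8

Convention: guaiane numbering is used throughout: C1 (olefinic ring-fusion carbon), C2, C3, C4 (bears methyl C15), C5 (ring-fusion CH), C6, C7 (bears carbinol carbon C11), C8 (bears the ester oxygen), C9, C10 (olefinic, bears methyl C14).

Assumption: ethyl (R)-3,4-epoxybutanoate is taken as a purchasable chiral-pool ester (it is the epoxide of bulk ethyl (R)-4-chloro-3-hydroxybutanoate).

Step 1
Reactants: 1 ethyl (R)-3,4-epoxybutanoate; 2 vinylmagnesium bromide
Product: 3 ethyl (3S)-3-hydroxyhex-5-enoate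
Conditions: 2 (1.5 equiv), CuI (10 mol %), THF, −40 → −20 °C; aqueous work-up
Reagents that add atoms: vinylmagnesium bromide (2), C=C[Mg]Br
Why: Copper-catalysed Grignard opening of the terminal epoxide is an SN2 attack at the unsubstituted carbon that outruns addition to the ester at low temperature, so the C8 carbinol centre is carried over untouched from the chiral pool (R becomes S only through the change in priorities).

Step 2
Reactants: 3 ethyl (3S)-3-hydroxyhex-5-enoate; 4 1-bromobut-2-yne
Product: 5 ethyl (2S,3S)-2-(but-2-yn-1-yl)-3-hydroxyhex-5-enoate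
Conditions: LiN(i-Pr)2 (2.2 equiv), THF, −78 → −20 °C; then 4, DMPU, −78 → −10 °C
Reagents that add atoms: 1-bromobut-2-yne (4), CC#CCBr
Why: In this Fráter–Seebach alkylation the chelated dilithio alkoxide-enolate should be alkylated by the reactive propargylic bromide on the face anti to the C8 substituent, which sets C7 (2S) in the anti relationship that becomes the trans C7/C8 arrangement of the ring.

Step 3
Reactants: 5 ethyl (2S,3S)-2-(but-2-yn-1-yl)-3-hydroxyhex-5-enoate; 6 methylmagnesium bromide
Product: 7 (3S,4S)-3-(but-2-yn-1-yl)-2-methylhept-6-ene-2,4-diol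
Conditions: 6 (5 equiv), THF, −20 °C → rt; aqueous work-up
Reagents that add atoms: methylmagnesium bromide (6), C[Mg]Br
Why: Double Grignard addition to the ester, after deprotonation of the free hydroxyl, should build the C11 carbinol with both of its methyl groups without touching the two stereocentres.

Step 4
Reactants: 7 (3S,4S)-3-(but-2-yn-1-yl)-2-methylhept-6-ene-2,4-diol; 8 2,2-dimethoxypropane
Product: 9 (5S,6S)-5-(but-2-yn-1-yl)-2,2,4,4-tetramethyl-6-(prop-2-en-1-yl)-1,3-dioxane
Conditions: 8, PPTS (cat.), CH2Cl2, rt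
Reagents that add atoms: 2,2-dimethoxypropane (8), COC(C)(C)OC
Why: Acid-catalysed transketalisation should tie the secondary and tertiary hydroxyls into a 1,3-dioxane that protects both oxygens and holds the two carbon arms trans and gauche to each other for the later ring closure.

Step 5
Reactants: 9 (5S,6S)-5-(but-2-yn-1-yl)-2,2,4,4-tetramethyl-6-(prop-2-en-1-yl)-1,3-dioxane
Product: 10 (5S,6S)-5-[(2Z)-but-2-en-1-yl]-2,2,4,4-tetramethyl-6-(prop-2-en-1-yl)-1,3-dioxane
Conditions: H2 (1 atm), Ni(OAc)2·4H2O/NaBH4 (nickel boride, 10 mol %), ethylenediamine, EtOH, rt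
Reagents that add atoms: none
Why: Amine-poisoned nickel boride should semi-hydrogenate the internal alkyne by syn addition to the Z-olefin while leaving the terminal vinyl group alone, fixing the geometry that later translates into the C4 configuration.

Step 6
Reactants: 10 (5S,6S)-5-[(2Z)-but-2-en-1-yl]-2,2,4,4-tetramethyl-6-(prop-2-en-1-yl)-1,3-dioxane
Product: 11 1-[(4S,5S)-5-[(2Z)-but-2-en-1-yl]-2,2,6,6-tetramethyl-1,3-dioxan-4-yl]propan-2-one
Conditions: PdCl2 (10 mol %), Cu(OAc)2·H2O (20 mol %), O2 (1 atm), DMA/H2O 7:1, rt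
Reagents that add atoms: water, O
Why: Tsuji–Wacker oxidation is selective for the monosubstituted olefin over the 1,2-disubstituted Z-olefin and should give the Markovnikov methyl ketone (C10 carbonyl, C14 methyl), the acetate-buffered variant sparing the ketal.

Step 7
Reactants: 11 1-[(4S,5S)-5-[(2Z)-but-2-en-1-yl]-2,2,6,6-tetramethyl-1,3-dioxan-4-yl]propan-2-one; 12 Cp2TiCl2; 13 cyclopropylmagnesium bromide
Product: 15 (5S,6S)-5-[(2Z)-but-2-en-1-yl]-6-(2-cyclopropylidenepropyl)-2,2,4,4-tetramethyl-1,3-dioxane, via dicyclopropyltitanocene 14 (not isolated)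
Conditions: 12, 13 (2 equiv), Et2O, −40 → 0 °C, salts filtered off; then 11, toluene, 55 °C, dark
Reagents that add atoms: cyclopropylmagnesium bromide (13), Br[Mg]C1CC1, whose cyclopropyl carbons are delivered through dicyclopropyltitanocene (14), [CH-]1CC1.[CH-]1CC1.[Ti+4].[cH-]1cccc1.[cH-]1cccc1
Why: In this Petasis-type alkylidenation, thermolysis of dicyclopropyltitanocene should release cyclopropane and a titanium cyclopropylidene that olefinates the ketone through an oxatitanacyclobutane under non-basic conditions, so the β-alkoxy ketone should not eliminate.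

Step 8
Reactants: 15 (5S,6S)-5-[(2Z)-but-2-en-1-yl]-6-(2-cyclopropylidenepropyl)-2,2,4,4-tetramethyl-1,3-dioxane
Product: 16 (4S,5S,7S,8S)-8,11-O-isopropylideneguai-1(10)-ene-8,11-diol (acetonide of 17; dioxane trans-fused to the cycloheptene at C7–C8)
Conditions: Ni(cod)2 (15 mol %), no phosphine, toluene (0.02 M), 60 °C
Reagents that add atoms: none
Why: Proposed new method: zerovalent nickel should insert into one of the two equivalent proximal C–C bonds of the strained alkylidenecyclopropane to give a 2-alkylidene-nickelacyclobutane, whose Ni–C(sp2) bond adds across the tethered Z-olefin (7-exo-trig migratory insertion, closing the seven-membered ring through C1–C5), and C(sp3)–C(sp3) reductive elimination from the resulting six-membered nickelacycle then closes the cyclopentane through C3–C4 and leaves the alkylidene double bond as the C1=C10 olefin. The closest known reactions are the proximal-mode (3+2) codimerisation of methylenecyclopropanes with electron-poor alkenes under phosphine-free Ni(cod)2 and the Ni(cod)2-catalysed (3+2+2) reactions of tethered alkylidenecyclopropanes, in which the π-partner likewise bonds to the cyclopropane carbon and the alkylidene double bond ends up inside the tether ring; an unactivated olefin and a seven-membered tether ring are the untested extensions. C4 follows from the Z geometry, because insertion and reductive elimination are both suprafacial and so place the C15 methyl cis to C6. C5 is set by the C7 and C8 centres: the trans-fused dioxane holds C6 and C9 pseudo-equatorial, so the olefin should add through a chair-like seven-membered transition state with the new C5–C4 bond pseudo-equatorial (H-5 cis to H-7). The step needs proximal rather than distal (trimethylenemethane-type) opening, which the fully substituted C10 (it would have to become quaternary in the distal mode) and the phosphine-free catalyst should favour.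

Step 9
Reactants: 16 (4S,5S,7S,8S)-8,11-O-isopropylideneguai-1(10)-ene-8,11-diol
Product: 17 (3S,3aS,5S,6S)-5-(2-hydroxypropan-2-yl)-3,8-dimethyl-1,2,3,3a,4,5,6,7-octahydroazulen-6-ol
Conditions: PPTS (0.2 equiv), MeOH, rt → 40 °C
Reagents that add atoms: none
Why: Mild acid-catalysed transketalisation to methanol should remove the strained, fully substituted ketal at an acidity where the tetrasubstituted olefin is not protonated, so that no transannular ether forms from the C11 hydroxyl.

Step 10
Reactants: 17 (3S,3aS,5S,6S)-5-(2-hydroxypropan-2-yl)-3,8-dimethyl-1,2,3,3a,4,5,6,7-octahydroazulen-6-ol; 18 (2E)-3-(4-acetoxyphenyl)prop-2-enoic acid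
Product: 19 (3S,3aS,5S,6S)-5-(2-hydroxypropan-2-yl)-3,8-dimethyl-1,2,3,3a,4,5,6,7-octahydroazulen-6-yl (2E)-3-(4-acetoxyphenyl)prop-2-enoate
Conditions: 18, DCC, DMAP, CH2Cl2, 0 °C → rt
Reagents that add atoms: (2E)-3-(4-acetoxyphenyl)prop-2-enoic acid (18), CC(=O)Oc1ccc(/C=C/C(=O)O)cc1
Why: Steglich esterification should acylate the secondary C8 hydroxyl selectively because the tertiary C11 hydroxyl is far less nucleophilic, with retention at C8 since its C–O bond is not broken.

Step 11
Reactants: 19 (3S,3aS,5S,6S)-5-(2-hydroxypropan-2-yl)-3,8-dimethyl-1,2,3,3a,4,5,6,7-octahydroazulen-6-yl (2E)-3-(4-acetoxyphenyl)prop-2-enoate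
Product: 20 (3S,3aS,5S,6S)-5-(2-hydroxypropan-2-yl)-3,8-dimethyl-1,2,3,3a,4,5,6,7-octahydroazulen-6-yl (2E)-3-(4-hydroxyphenyl)prop-2-enoate (CNP0403230.1)
Conditions: K2CO3 (0.2 equiv), MeOH, 0 °C
Reagents that add atoms: none
Why: Base-catalysed methanolysis should cleave the aryl acetate much faster than the hindered alkyl cinnamate and so release the free phenol of the target.

**Compound list**

1 | ethyl (R)-3,4-epoxybutanoate (ethyl 2-[(2R)-oxiran-2-yl]acetate) | CCOC(=O)C[C@@H]1CO1 | starting material
2 | vinylmagnesium bromide | C=C[Mg]Br | starting material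
3 | ethyl (3S)-3-hydroxyhex-5-enoate | C=CC[C@H](O)CC(=O)OCC | intermediate
4 | 1-bromobut-2-yne | CC#CCBr | starting material
5 | ethyl (2S,3S)-2-(but-2-yn-1-yl)-3-hydroxyhex-5-enoate | C=CC[C@H](O)[C@H](CC#CC)C(=O)OCC | intermediate
6 | methylmagnesium bromide | C[Mg]Br | starting material
7 | (3S,4S)-3-(but-2-yn-1-yl)-2-methylhept-6-ene-2,4-diol | C=CC[C@H](O)[C@H](CC#CC)C(C)(C)O | intermediate
8 | 2,2-dimethoxypropane | COC(C)(C)OC | starting material
9 | (5S,6S)-5-(but-2-yn-1-yl)-2,2,4,4-tetramethyl-6-(prop-2-en-1-yl)-1,3-dioxane | C=CC[C@@H]1OC(C)(C)OC(C)(C)[C@H]1CC#CC | intermediate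
10 | (5S,6S)-5-[(2Z)-but-2-en-1-yl]-2,2,4,4-tetramethyl-6-(prop-2-en-1-yl)-1,3-dioxane | C=CC[C@@H]1OC(C)(C)OC(C)(C)[C@H]1C/C=C\C | intermediate
11 | 1-[(4S,5S)-5-[(2Z)-but-2-en-1-yl]-2,2,6,6-tetramethyl-1,3-dioxan-4-yl]propan-2-one | CC(=O)C[C@@H]1OC(C)(C)OC(C)(C)[C@H]1C/C=C\C | intermediate
12 | bis(cyclopentadienyl)titanium dichloride, Cp2TiCl2 | [Cl-].[Cl-].[Ti+4].[cH-]1cccc1.[cH-]1cccc1 | starting material
13 | cyclopropylmagnesium bromide | Br[Mg]C1CC1 | starting material
14 | dicyclopropyltitanocene, Cp2Ti(c-C3H5)2 | [CH-]1CC1.[CH-]1CC1.[Ti+4].[cH-]1cccc1.[cH-]1cccc1 | intermediate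
15 | (5S,6S)-5-[(2Z)-but-2-en-1-yl]-6-(2-cyclopropylidenepropyl)-2,2,4,4-tetramethyl-1,3-dioxane | CC(=C1CC1)C[C@@H]2OC(C)(C)OC(C)(C)[C@H]2C/C=C\C | intermediate
16 | (4S,5S,7S,8S)-8,11-O-isopropylideneguai-1(10)-ene-8,11-diol | CC1=C2CC[C@H](C)[C@@H]2C[C@@H]3C(C)(C)OC(C)(C)O[C@H]3C1 | intermediate
17 | (3S,3aS,5S,6S)-5-(2-hydroxypropan-2-yl)-3,8-dimethyl-1,2,3,3a,4,5,6,7-octahydroazulen-6-ol | CC1=C2CC[C@H](C)[C@@H]2C[C@H](C(C)(C)O)[C@@H](O)C1 | intermediate
18 | (2E)-3-(4-acetoxyphenyl)prop-2-enoic acid | CC(=O)Oc1ccc(/C=C/C(=O)O)cc1 | starting material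
19 | (3S,3aS,5S,6S)-5-(2-hydroxypropan-2-yl)-3,8-dimethyl-1,2,3,3a,4,5,6,7-octahydroazulen-6-yl (2E)-3-(4-acetoxyphenyl)prop-2-enoate | CC1=C2CC[C@H](C)[C@@H]2C[C@H](C(C)(C)O)[C@@H](OC(=O)/C=C/c2ccc(OC(C)=O)cc2)C1 | intermediate
20 | (3S,3aS,5S,6S)-5-(2-hydroxypropan-2-yl)-3,8-dimethyl-1,2,3,3a,4,5,6,7-octahydroazulen-6-yl (2E)-3-(4-hydroxyphenyl)prop-2-enoate (CNP0403230.1) | CC1=C2CC[C@H](C)[C@@H]2C[C@H](C(C)(C)O)[C@@H](OC(=O)/C=C/c2ccc(O)cc2)C1 | target

Total step count: 11. Longest linear sequence: 11 steps (1 → 20).

**Steps most likely to fail**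

1. Step 8 (proposed new method). The cyclopropane may open in the distal, trimethylenemethane-type sense, so that bonds form at C10 instead of C1. The alkylnickel formed after insertion may undergo β-hydride elimination instead of reductive elimination. The unactivated Z-olefin may fail to insert, or may isomerise to E first. The fallback uses known chemistry, sets out from ketone 11 and comes back at cycloadduct 16. Kinetic deprotonation on the methyl side (KN(SiMe3)2, THF, −78 °C) and trapping with PhNTf2 should give the enol triflate F1. Suzuki–Miyaura coupling with cyclopropylboronic acid (Pd(OAc)2, PCy3, K3PO4, toluene/H2O, 90 °C) should give the 2-cyclopropylallyl dioxane F2, an α-ene-vinylcyclopropane. The established intramolecular (3+2) cycloaddition of such substrates under monovalent rhodium ([Rh(CO)2Cl]2, toluene, 110 °C) forms the same C3–C4 and C1–C5 bonds through a π-allyl rhodacycle and should give the cis-fused exocyclic olefin F3. Olefin isomerisation (RhCl3·3H2O, EtOH, 70 °C) into the tetrasubstituted C1=C10 position then returns to 16.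

2. Step 7. Carbene transfer to the hindered, enolisable methyl ketone may be slow relative to thermal decay of the titanium reagent, and enolisation with loss of the β-alkoxy group may compete. The fallback sets out from 11 and comes back at 15 by a two-stage Peterson olefination. Addition of 1-(trimethylsilyl)cyclopropyllithium (from (1-bromocyclopropyl)trimethylsilane and n-BuLi, with CeCl3, THF, −78 °C) should give the β-hydroxysilane F4. Syn-elimination of silanolate with KH in THF should then give 15.

3. Step 10. Acylation of the C8 hydroxyl, flanked by the hydroxyisopropyl-bearing C7, may be slow, so that rearrangement of the O-acylisourea to the N-acylurea or acyl transfer to the tertiary hydroxyl takes over. The fallback sets out from diol 17 and comes back at target 20, bypassing 19 and step 11. Acylation with the small electrophile acryloyl chloride (Et3N, DMAP, CH2Cl2, 0 °C) should give the acrylate F5. Mizoroki–Heck arylation with unprotected 4-iodophenol (Pd(OAc)2, NaHCO3, Bu4NCl, DMF, 70 °C) should then give the (E)-coumarate 20 without touching the tetrasubstituted ring olefin.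

**Further compounds**

F1 | step 8 | 3-[(4S,5S)-5-[(2Z)-but-2-en-1-yl]-2,2,6,6-tetramethyl-1,3-dioxan-4-yl]prop-1-en-2-yl trifluoromethanesulfonate | C=C(OS(=O)(=O)C(F)(F)F)C[C@@H]1OC(C)(C)OC(C)(C)[C@H]1C/C=C\C
F2 | step 8 | (5S,6S)-5-[(2Z)-but-2-en-1-yl]-6-(2-cyclopropylprop-2-en-1-yl)-2,2,4,4-tetramethyl-1,3-dioxane | C=C(C1CC1)C[C@@H]2OC(C)(C)OC(C)(C)[C@H]2C/C=C\C
F3 | step 8 | (1R,4S,5S,7S,8S)-8,11-O-isopropylideneguai-10(14)-ene-8,11-diol (cis-fused) | C=C1[C@@H]2CC[C@H](C)[C@@H]2C[C@@H]3C(C)(C)OC(C)(C)O[C@H]3C1
F4 | step 7 | 1-[(4S,5S)-5-[(2Z)-but-2-en-1-yl]-2,2,6,6-tetramethyl-1,3-dioxan-4-yl]-2-[1-(trimethylsilyl)cyclopropyl]propan-2-ol (both carbinol epimers) | CC(O)(C[C@@H]1OC(C)(C)OC(C)(C)[C@H]1C/C=C\C)C1(CC1)[Si](C)(C)C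
F5 | step 10 | (3S,3aS,5S,6S)-5-(2-hydroxypropan-2-yl)-3,8-dimethyl-1,2,3,3a,4,5,6,7-octahydroazulen-6-yl prop-2-enoate | CC1=C2CC[C@H](C)[C@@H]2C[C@H](C(C)(C)O)[C@@H](OC(=O)C=C)C1
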